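## Retrosynthetic overview

1. Broussoflavonol G comes from its 7-O-MOM ether by one acetal cleavage. That ether is cut at C2–C1′ into a finished A/C half (a 2-unsubstituted 3-hydroxychromone) and a finished B half (3,4-diprenylcatechol).
2. The C2–C1′ bond is made by an anodic dehydrogenative C–H/C–H coupling. Ring B is oxidised to its o-quinone, C2 of ring C adds to it, and both rings re-aromatise to the oxidation level of the target.
3. Enabling feature, ring B: it is a C4′/C5′ catechol. In its o-quinone C1′ (para to O4′, β to C5′=O) is the only unsubstituted β-carbon, because C2′ and C3′ carry prenyl groups. Ring C: it is a 3-hydroxy-4-pyranone, and its C3–OH enol makes C2–H a carbon nucleophile.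
4. A/C half: ring A is bought as phloracetophenone. Ring C is closed at O1–C2 through an enaminone, C3–OH comes from epoxidation/isomerisation, and the C8 prenyl comes from a para-Claisen–Cope shift from O5.
5. B half: ring B is bought as 4-bromocatechol. The C3′ prenyl is introduced by lithiation between Br and OMOM, the C2′ prenyl by Br/Li exchange.

Key step: step 10

Assumption: the target has no stereocentre. Rotation about C2–C1′ is taken to be fast at room temperature, so the compound is one achiral species and no step has to control configuration. The prenyl alkenes carry two identical methyl groups and have no E/Z isomers.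

## Route

Step 1
Reactants: 1 2,4,6-trihydroxyacetophenone
Product: 2 1-[2,6-dihydroxy-4-(methoxymethoxy)phenyl]ethanone
Conditions: MOMCl (1.0 equiv), K2CO3 (1.1 equiv), acetone, 0 °C → rt
Reagents that add atoms: chloromethyl methyl ether (MOMCl), COCCl
Why: Williamson-type O-alkylation: the 4-OH is the most acidic hydroxyl and the only one not hydrogen-bonded to the acetyl group, so one equivalent of the hard electrophile MOMCl should react there and leave a mirror-symmetric diol.

Step 2
Reactants: 2 1-[2,6-dihydroxy-4-(methoxymethoxy)phenyl]ethanone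
Product: 3 1-[2-hydroxy-4-(methoxymethoxy)-6-(3-methylbut-2-enyloxy)phenyl]ethanone
Conditions: prenyl bromide (1.05 equiv), K2CO3 (1.2 equiv), acetone, reflux
Reagents that add atoms: prenyl bromide (1-bromo-3-methylbut-2-ene), CC(C)=CCBr
Why: Williamson ether synthesis on one of two equivalent ortho hydroxyls, after which the remaining OH is locked in a strong hydrogen bond to the ketone and should resist a second alkylation.

Step 3
Reactants: 3 1-[2-hydroxy-4-(methoxymethoxy)-6-(3-methylbut-2-enyloxy)phenyl]ethanone
Product: 5 7-(methoxymethoxy)-5-(3-methylbut-2-enyloxy)-4H-chromen-4-one, via enaminone 4 (not isolated)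
Conditions: DMF-DMA, toluene, 100 °C; concentrate; AcOH, 60 °C
Reagents that add atoms: N,N-dimethylformamide dimethyl acetal (DMF-DMA), COC(OC)N(C)C
Why: Enaminone route to chromones: condensation of the methyl ketone with DMF-DMA gives 4, and weak acid triggers oxa-Michael addition of the only free phenol and loss of dimethylamine, which closes ring C (O1–C2) and fixes the prenyloxy group at C5 without harming the MOM or prenyl ether.

Step 4
Reactants: 5 7-(methoxymethoxy)-5-(3-methylbut-2-enyloxy)-4H-chromen-4-one
Product: 7 3-hydroxy-7-(methoxymethoxy)-5-(3-methylbut-2-enyloxy)-4H-chromen-4-one, via chromone epoxide 6 (not isolated)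
Conditions: 30% aq. H2O2, 2 M aq. NaOH, CH2Cl2/MeOH, 0 °C; extractive work-up; p-TsOH·H2O (10 mol %), CH2Cl2, 0 °C → rt
Reagents that add atoms: hydrogen peroxide, OO
Why: Weitz–Scheffer epoxidation followed by acid-catalysed epoxide-to-enol isomerisation: hydroperoxide adds only to the electrophilic C2 of the pyranone and ignores the electron-rich prenyl alkene, and opening of the C2–O bond of the racemic cis-epoxide 6 through the O1-stabilised cation with loss of H3 gives the 3-hydroxychromone, so both transient stereocentres vanish.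

Step 5
Reactants: 7 3-hydroxy-7-(methoxymethoxy)-5-(3-methylbut-2-enyloxy)-4H-chromen-4-one
Product: 9 3,5-dihydroxy-7-(methoxymethoxy)-8-(3-methylbut-2-enyl)-4H-chromen-4-one, via ortho-dienone 8 (not isolated)
Conditions: Eu(fod)3 (10 mol %), NaHCO3, PhCl, 85 °C
Reagents that add atoms: none
Why: Europium(III)-catalysed para-Claisen–Cope rearrangement as known for 5-O-prenyl flavonoids: the [3,3] shift from O5 to C6 gives the racemic dienone 8, a second [3,3] shift moves the group to C8 with the normal prenyl connectivity, and enolisation gives the chelated 5-OH.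

Step 6
Reactants: 10 4-bromobenzene-1,2-diol
Product: 11 4-bromo-1,2-bis(methoxymethoxy)benzene
Conditions: NaH (2.2 equiv), DMF, 0 °C; MOMCl (2.3 equiv), 0 °C → rt, N2
Reagents that add atoms: chloromethyl methyl ether (MOMCl), COCCl
Why: Double Williamson-type O-alkylation of the catecholate, giving two MOM groups that protect the catechol and direct the next metalation.

Step 7
Reactants: 11 4-bromo-1,2-bis(methoxymethoxy)benzene
Product: 13 1-bromo-3,4-bis(methoxymethoxy)-2-(3-methylbut-2-enyl)benzene, via aryllithium 12 (not isolated)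
Conditions: LDA (1.1 equiv), THF, −78 °C; CuBr·SMe2 (10 mol %), prenyl bromide (1.3 equiv), −78 → −40 °C
Reagents that add atoms: prenyl bromide (1-bromo-3-methylbut-2-ene), CC(C)=CCBr
Why: Directed ortho-metalation: H3 lies between bromine and an OMOM group and is by far the most acidic ring proton, aryllithium 12 should be stable towards loss of LiBr at −78 °C, and the copper-catalysed allylic substitution of prenyl bromide should occur at its unhindered CH2 end (SN2).

Step 8
Reactants: 13 1-bromo-3,4-bis(methoxymethoxy)-2-(3-methylbut-2-enyl)benzene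
Product: 15 1,2-bis(methoxymethoxy)-3,4-bis(3-methylbut-2-enyl)benzene, via aryllithium 14 (not isolated)
Conditions: n-BuLi (1.05 equiv), THF, −78 °C; CuBr·SMe2 (10 mol %), prenyl bromide (1.3 equiv), −78 → 0 °C
Reagents that add atoms: prenyl bromide (1-bromo-3-methylbut-2-ene), CC(C)=CCBr
Why: Bromine–lithium exchange, faster at −78 °C than deprotonation of the benzylic/allylic CH2, followed by the same copper-catalysed SN2 allylation.

Step 9
Reactants: 15 1,2-bis(methoxymethoxy)-3,4-bis(3-methylbut-2-enyl)benzene
Product: 16 3,4-bis(3-methylbut-2-enyl)benzene-1,2-diol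
Conditions: 2 M aq. HCl (cat. amount), MeOH, 45 °C, Ar
Reagents that add atoms: none
Why: Acid-catalysed acetal exchange with methanol (standard MOM cleavage), run dilute and only warm, conditions under which o-prenylphenols are commonly released without cyclisation to chromans.

Step 10
Reactants: 9 3,5-dihydroxy-7-(methoxymethoxy)-8-(3-methylbut-2-enyl)-4H-chromen-4-one, 16 3,4-bis(3-methylbut-2-enyl)benzene-1,2-diol
Product: 18 2-[4,5-dihydroxy-2,3-bis(3-methylbut-2-enyl)phenyl]-3,5-dihydroxy-7-(methoxymethoxy)-8-(3-methylbut-2-enyl)-4H-chromen-4-one, via o-quinone 17 (not isolated)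
Conditions: undivided cell, graphite-felt anode, Pt cathode, controlled potential on the first anodic wave of 16 (ca. +0.4 V vs Ag/AgCl, to be set by cyclic voltammetry), MeCN/0.2 M aq. phosphate buffer pH 7 (1:1), 5 °C, Ar, 16 (1.1 equiv) added slowly, ca. 2 F per mol of 16
Reagents that add atoms: none
Why: Proposed new method: at a potential set on the first wave of 16 only the catechol should be oxidised (2 e−, 2 H+) to o-quinone 17, since the prenyl alkenes and chromone 9 need clearly higher potentials, while protons are reduced to H2 at the cathode. The enolate of the 3-hydroxy-4-pyranone of 9, a kojic-acid-type enol that takes up carbon electrophiles at the ring carbon next to the enol oxygen (C2), should then add in a Michael (1,4) sense to C5 of 17, and two proton shifts re-aromatise ring B to the catechol and ring C to the 3-hydroxychromone, so the C2–C1′ bond, the flavonol oxidation level and the free catechol all arise in one EC sequence from two C–H bonds. The closest known reaction type is the anodic oxidation of catechols in the presence of enolic C–H acids (4-hydroxycoumarin, dimedone, acetylacetone), in which 4-alkyl-o-quinones take carbon nucleophiles at C5. No ring is closed and no stereocentre is formed. Site selectivity on 17 is secured by the prenyl groups at C3 and C4, which leave C5 as the only free β-carbon (C6 would need a 1,6-addition) and also block the position needed for a coumestan-type second oxidation/oxa-Michael closure, and site selectivity on 9 is secured by the 7-O-MOM group and the chelated 5-OH, which keep ring A un-ionised at pH 7 so that its C6 cannot compete with the enolate carbon C2. Over-oxidation should be held back because the chromonyl group is an acceptor and the C2′ prenyl group twists ring B out of conjugation with the C3 enol, so 18 should be harder to oxidise than 16 and any quinone of 18 should be reduced back by remaining 16.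

Step 11
Reactants: 18 2-[4,5-dihydroxy-2,3-bis(3-methylbut-2-enyl)phenyl]-3,5-dihydroxy-7-(methoxymethoxy)-8-(3-methylbut-2-enyl)-4H-chromen-4-one
Product: 19 broussoflavonol G
Conditions: 2 M aq. HCl (cat. amount), MeOH, 45 °C, Ar, dark
Reagents that add atoms: none
Why: Acid-catalysed acetal exchange with methanol (MOM cleavage), as routinely used as the last step for prenylated flavonoids, with exclusion of air to protect the catechol and mild acid to avoid chroman formation.

## Compound list

1 | 2,4,6-trihydroxyacetophenone | CC(=O)c1c(O)cc(O)cc1O | starting material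
2 | 1-[2,6-dihydroxy-4-(methoxymethoxy)phenyl]ethanone | CC(=O)c1c(O)cc(OCOC)cc1O | intermediate
3 | 1-[2-hydroxy-4-(methoxymethoxy)-6-(3-methylbut-2-enyloxy)phenyl]ethanone | CC(=O)c1c(O)cc(OCOC)cc1OCC=C(C)C | intermediate
4 | (E)-3-(dimethylamino)-1-[2-hydroxy-4-(methoxymethoxy)-6-(3-methylbut-2-enyloxy)phenyl]prop-2-en-1-one | CN(C)/C=C/C(=O)c1c(O)cc(OCOC)cc1OCC=C(C)C | intermediate
5 | 7-(methoxymethoxy)-5-(3-methylbut-2-enyloxy)-4H-chromen-4-one | O=c1ccoc2cc(OCOC)cc(OCC=C(C)C)c12 | intermediate
6 | (±)-cis-2,3-epoxy-7-(methoxymethoxy)-5-(3-methylbut-2-enyloxy)chroman-4-one (racemic, one enantiomer drawn) | O=C1[C@@H]2O[C@@H]2Oc2cc(OCOC)cc(OCC=C(C)C)c12 | intermediate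
7 | 3-hydroxy-7-(methoxymethoxy)-5-(3-methylbut-2-enyloxy)-4H-chromen-4-one | O=c1c(O)coc2cc(OCOC)cc(OCC=C(C)C)c12 | intermediate
8 | (±)-3-hydroxy-7-(methoxymethoxy)-6-(2-methylbut-3-en-2-yl)-4H-chromene-4,5(6H)-dione (racemic at C6) | O=C1C(O)=COC2=C1C(=O)C(C(C)(C)C=C)C(OCOC)=C2 | intermediate
9 | 3,5-dihydroxy-7-(methoxymethoxy)-8-(3-methylbut-2-enyl)-4H-chromen-4-one | O=c1c(O)coc2c(CC=C(C)C)c(OCOC)cc(O)c12 | intermediate
10 | 4-bromobenzene-1,2-diol | Oc1ccc(Br)cc1O | starting material
11 | 4-bromo-1,2-bis(methoxymethoxy)benzene | COCOc1ccc(Br)cc1OCOC | intermediate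
12 | [6-bromo-2,3-bis(methoxymethoxy)phenyl]lithium | COCOc1ccc(Br)c([Li])c1OCOC | intermediate
13 | 1-bromo-3,4-bis(methoxymethoxy)-2-(3-methylbut-2-enyl)benzene | COCOc1ccc(Br)c(CC=C(C)C)c1OCOC | intermediate
14 | [3,4-bis(methoxymethoxy)-2-(3-methylbut-2-enyl)phenyl]lithium | COCOc1ccc([Li])c(CC=C(C)C)c1OCOC | intermediate
15 | 1,2-bis(methoxymethoxy)-3,4-bis(3-methylbut-2-enyl)benzene | COCOc1ccc(CC=C(C)C)c(CC=C(C)C)c1OCOC | intermediate
16 | 3,4-bis(3-methylbut-2-enyl)benzene-1,2-diol | Oc1ccc(CC=C(C)C)c(CC=C(C)C)c1O | intermediate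
17 | 3,4-bis(3-methylbut-2-enyl)cyclohexa-3,5-diene-1,2-dione | O=C1C=CC(CC=C(C)C)=C(CC=C(C)C)C1=O | intermediate
18 | 2-[4,5-dihydroxy-2,3-bis(3-methylbut-2-enyl)phenyl]-3,5-dihydroxy-7-(methoxymethoxy)-8-(3-methylbut-2-enyl)-4H-chromen-4-one | COCOc1cc(O)c2c(=O)c(O)c(-c3cc(O)c(O)c(CC=C(C)C)c3CC=C(C)C)oc2c1CC=C(C)C | intermediate
19 | broussoflavonol G | CC(C)=CCc1c(-c2oc3c(CC=C(C)C)c(O)cc(O)c3c(=O)c2O)cc(O)c(O)c1CC=C(C)C | target

## Step count and risks

Total step count: 11.
Longest linear sequence: 7 steps (steps 1–5, 10, 11).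

**Risk 1, step 10.**
- Quinone 17 may tautomerise through its doubly activated (benzylic and allylic) CH2 groups to quinone methides. These would be lost by chromene formation or oligomerisation before 9 captures the quinone.
- The enolate may attack through oxygen instead of C2.
- The product may be oxidised further at the anode.

The fallback uses only known chemistry. It sets out from 3 and comes back at 19. It builds ring C around a preformed aryl–carbon bond (Claisen–Schmidt condensation, then Algar–Flynn–Oyamada oxidation). Commercial 2-bromo-4,5-dihydroxybenzaldehyde is treated with MOMCl/DIPEA to give 2-bromo-4,5-bis(methoxymethoxy)benzaldehyde F1. Ethylene glycol/PPTS then gives its dioxolane F2. Lithiation with LDA between Br and OMOM and prenylation, as in step 7, should give the 3-prenyl bromide F3. Br/Li exchange and prenylation, as in step 8, should give the diprenyl dioxolane F4. PPTS in wet acetone should release 4,5-bis(methoxymethoxy)-2,3-diprenylbenzaldehyde F5 without loss of MOM. Condensation of F5 with 3 (KOH, EtOH, rt) should give the chalcone F6. Alkaline H2O2 in MeOH at low temperature should give the 5-O-prenyl flavonol F7. Eu(fod)3 in PhCl at 85 °C should give the 8-prenyl flavonol F8. HCl/MeOH as in step 11 removes the three MOM groups and gives 19.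

**Risk 2, step 4.**
- Hydroxide may open the pyranone ring (retro-Claisen loss of the formyl carbon) in competition with epoxidation.
- The acid isomerisation may cost the MOM group or the acid-labile O5 prenyl ether.

The fallback sets out from 4, which is isolated after the DMF-DMA stage of step 3 instead of being cyclised, and comes back at 7. It uses the known C–H acyloxylation/chromone annulation of o-hydroxyaryl enaminones. Dibenzoyl peroxide in toluene at 80 °C should give 3-benzoyloxy-7-(methoxymethoxy)-5-(3-methylbut-2-enyloxy)-4H-chromen-4-one F9. Methanolysis (K2CO3, MeOH, 0 °C) then frees the 3-OH and gives 7. This avoids both the epoxide and any acid.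

**Risk 3, step 5.**
- The free 3-hydroxy-4-keto unit may bind the europium catalyst.
- The sequence may stop after the first [3,3] shift by enolisation of 8, so the group would stay at C6 in its reversed form.

The fallback sets out from 7 and comes back at 9. It moves the substrate into the precedented class of 3-O-acylated 5-O-prenyl ethers. Ac2O/pyridine should give the 3-acetate F10. Eu(fod)3, NaHCO3, PhCl, 85 °C should give the rearranged 3-acetoxy-5-hydroxy-8-prenylchromone F11. K2CO3/MeOH at 0 °C removes the acetate and gives 9.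

## Further compounds

F1 | step 10 | 2-bromo-4,5-bis(methoxymethoxy)benzaldehyde | O=Cc1cc(OCOC)c(OCOC)cc1Br
F2 | step 10 | 2-[2-bromo-4,5-bis(methoxymethoxy)phenyl]-1,3-dioxolane | Brc1cc(OCOC)c(OCOC)cc1C1OCCO1
F3 | step 10 | 2-[2-bromo-4,5-bis(methoxymethoxy)-3-(3-methylbut-2-enyl)phenyl]-1,3-dioxolane | Brc1c(CC=C(C)C)c(OCOC)c(OCOC)cc1C1OCCO1
F4 | step 10 | 2-[4,5-bis(methoxymethoxy)-2,3-bis(3-methylbut-2-enyl)phenyl]-1,3-dioxolane | CC(C)=CCc1c(CC=C(C)C)c(OCOC)c(OCOC)cc1C1OCCO1
F5 | step 10 | 4,5-bis(methoxymethoxy)-2,3-bis(3-methylbut-2-enyl)benzaldehyde | CC(C)=CCc1c(CC=C(C)C)c(OCOC)c(OCOC)cc1C=O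
F6 | step 10 | (E)-3-[4,5-bis(methoxymethoxy)-2,3-bis(3-methylbut-2-enyl)phenyl]-1-[2-hydroxy-4-(methoxymethoxy)-6-(3-methylbut-2-enyloxy)phenyl]prop-2-en-1-one | COCOc1cc(O)c(C(=O)/C=C/c2cc(OCOC)c(OCOC)c(CC=C(C)C)c2CC=C(C)C)c(OCC=C(C)C)c1
F7 | step 10 | 2-[4,5-bis(methoxymethoxy)-2,3-bis(3-methylbut-2-enyl)phenyl]-3-hydroxy-7-(methoxymethoxy)-5-(3-methylbut-2-enyloxy)-4H-chromen-4-one | COCOc1cc(OCC=C(C)C)c2c(=O)c(O)c(-c3cc(OCOC)c(OCOC)c(CC=C(C)C)c3CC=C(C)C)oc2c1
F8 | step 10 | 2-[4,5-bis(methoxymethoxy)-2,3-bis(3-methylbut-2-enyl)phenyl]-3,5-dihydroxy-7-(methoxymethoxy)-8-(3-methylbut-2-enyl)-4H-chromen-4-one | COCOc1cc(O)c2c(=O)c(O)c(-c3cc(OCOC)c(OCOC)c(CC=C(C)C)c3CC=C(C)C)oc2c1CC=C(C)C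
F9 | step 4 | 3-benzoyloxy-7-(methoxymethoxy)-5-(3-methylbut-2-enyloxy)-4H-chromen-4-one | O=C(Oc1coc2cc(OCOC)cc(OCC=C(C)C)c2c1=O)c1ccccc1
F10 | step 5 | 3-acetoxy-7-(methoxymethoxy)-5-(3-methylbut-2-enyloxy)-4H-chromen-4-one | CC(=O)Oc1coc2cc(OCOC)cc(OCC=C(C)C)c2c1=O
F11 | step 5 | 3-acetoxy-5-hydroxy-7-(methoxymethoxy)-8-(3-methylbut-2-enyl)-4H-chromen-4-one | CC(=O)Oc1coc2c(CC=C(C)C)c(OCOC)cc(O)c2c1=O
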